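## Retrosynthetic overview

1. Target 22 ⇐ diol 21 (double acetylation) ⇐ nor-lactone 19 (C11 methylation of the trans-fused lactone enolate).
2. Key disconnection C6–C7: 19 ⇐ acyclic epoxy enal–enoate 17. SmI2 turns the C6 aldehyde carbon into a ketyl that attacks the enoate β-carbon C7, closing the ten-membered ring and the γ-lactone in one step.
3. 17 ⇐ diol 13 by cross-metathesis, acetal hydrolysis and hydroxyl-directed epoxidation (C1/C10 set from C9).
4. 13 ⇐ lactol 9 ⇐ δ-lactone 8 (RCM; the six-membered ring locks the Z-1(10) olefin) ⇐ C5 enal 1; two Brown allylations set C3 and C9.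
5. Ring order: temporary δ-lactone (step 3, opened in step 5), then oxirane (step 8), then carbocycle and γ-lactone together (step 9).

Assumption: (E)-4,4-dimethoxy-2-methylbut-2-enal 1 is bought as a carotenoid C5 building block; germacrane numbering (C1–C15) is used in the comments.

## Route

Step 1
Reactants: 1 (E)-4,4-dimethoxy-2-methylbut-2-enal; 2 allylmagnesium bromide
Product: 5 (S,E)-7,7-dimethoxy-5-methylhepta-1,5-dien-4-ol, via (−)-B-allyldiisopinocampheylborane 3 (not isolated), via diisopinocampheylborinate 4 (not isolated)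
Conditions: (−)-Ipc2BOMe (1.2 equiv), 2 (1.15 equiv), Et2O, −78 °C to rt; then 1, −78 °C, 3 h; then 3 M NaOH, 30% H2O2, rt
Reagents that add atoms: none
Why: Brown asymmetric allylboration, in which the (+)-α-pinene-derived allylborane adds to the Si face of the enal through a chair Zimmerman–Traxler transition state and so gives the (S)-carbinol at C3, with acetal and trisubstituted olefin untouched.

Step 2
Reactants: 5 (S,E)-7,7-dimethoxy-5-methylhepta-1,5-dien-4-ol; 6 methacryloyl chloride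
Product: 7 (S,E)-7,7-dimethoxy-5-methylhepta-1,5-dien-4-yl 2-methylprop-2-enoate
Conditions: Et3N (2 equiv), DMAP (10 mol %), CH2Cl2, 0 °C to rt
Reagents that add atoms: none
Why: DMAP-catalysed O-acylation of the secondary alcohol, which touches no stereocentre and brings in C9, C10 and C14.

Step 3
Reactants: 7 (S,E)-7,7-dimethoxy-5-methylhepta-1,5-dien-4-yl 2-methylprop-2-enoate
Product: 8 (S)-6-[(E)-4,4-dimethoxybut-2-en-2-yl]-3-methyl-5,6-dihydro-2H-pyran-2-one
Conditions: second-generation Grubbs catalyst (H2IMes)(PCy3)Cl2Ru=CHPh (5 mol %), CH2Cl2 (0.01 M), 40 °C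
Reagents that add atoms: none
Why: Ring-closing metathesis of the terminal vinyl group onto the methacrylate gives the six-membered α-methyl unsaturated lactone, whose ring forces the future C1=C10 olefin to be Z (C2 cis to C9), while the hindered trisubstituted C4=C5 olefin does not react.

Step 4
Reactants: 8 (S)-6-[(E)-4,4-dimethoxybut-2-en-2-yl]-3-methyl-5,6-dihydro-2H-pyran-2-one
Product: 9 (2RS,6S)-6-[(E)-4,4-dimethoxybut-2-en-2-yl]-3-methyl-5,6-dihydro-2H-pyran-2-ol
Conditions: i-Bu2AlH (1.1 equiv), CH2Cl2, −78 °C; aqueous Rochelle salt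
Reagents that add atoms: none
Why: Low-temperature 1,2-reduction of the lactone carbonyl by i-Bu2AlH stops at the aluminium hemiacetal, which gives the lactol (a masked (Z)-enal at C9) on work-up.

Step 5
Reactants: 9 (2RS,6S)-6-[(E)-4,4-dimethoxybut-2-en-2-yl]-3-methyl-5,6-dihydro-2H-pyran-2-ol; 2 allylmagnesium bromide
Product: 13 (4R,5Z,8S,9E)-11,11-dimethoxy-5,9-dimethylundeca-1,5,9-triene-4,8-diol, via (+)-B-allyldiisopinocampheylborane 10 (not isolated), via hydroxy enal 11 (not isolated), via diisopinocampheylborinate 12 (not isolated)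
Conditions: (+)-Ipc2BOMe (2.4 equiv), 2 (2.3 equiv), Et2O, −78 °C to rt; then 9, −78 to 0 °C; then 3 M NaOH, 30% H2O2, rt
Reagents that add atoms: none
Why: Brown allylboration of the ring-opened (Z)-hydroxy enal, in which the (−)-α-pinene-derived reagent attacks the Re face through the chair transition state to give the (R)-carbinol at C9 by reagent control, with the Z olefin kept.

Step 6
Reactants: 13 (4R,5Z,8S,9E)-11,11-dimethoxy-5,9-dimethylundeca-1,5,9-triene-4,8-diol; 14 methyl acrylate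
Product: 15 methyl (2E,5R,6Z,9S,10E)-5,9-dihydroxy-12,12-dimethoxy-6,10-dimethyldodeca-2,6,10-trienoate
Conditions: second-generation Hoveyda–Grubbs catalyst (H2IMes)Cl2Ru=CH(C6H4-2-O-i-Pr) (5 mol %), 14 (5 equiv), CH2Cl2, 40 °C
Reagents that add atoms: none
Why: Olefin cross-metathesis of the only monosubstituted olefin with the electron-poor acrylate gives the (E)-enoate selectively, the two trisubstituted olefins and the free diol being tolerated.

Step 7
Reactants: 15 methyl (2E,5R,6Z,9S,10E)-5,9-dihydroxy-12,12-dimethoxy-6,10-dimethyldodeca-2,6,10-trienoate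
Product: 16 methyl (2E,5R,6Z,9S,10E)-5,9-dihydroxy-6,10-dimethyl-12-oxododeca-2,6,10-trienoate
Conditions: PPTS (10 mol %), acetone–H2O 10:1, rt
Reagents that add atoms: water, O
Why: Mild acid-catalysed acetal hydrolysis, fast for an allylic dimethyl acetal, frees the C6 enal before any epoxide is present and makes the C4=C5 olefin electron-poor.

Step 8
Reactants: 16 methyl (2E,5R,6Z,9S,10E)-5,9-dihydroxy-6,10-dimethyl-12-oxododeca-2,6,10-trienoate
Product: 17 methyl (2E,5R)-5-hydroxy-5-[(2S,3R)-3-[(2S,3E)-2-hydroxy-3-methyl-5-oxopent-3-en-1-yl]-2-methyloxiran-2-yl]pent-2-enoate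
Conditions: mCPBA (1.1 equiv), NaHCO3 (3 equiv), CH2Cl2, −20 to 0 °C
Reagents that add atoms: mCPBA (3-chloroperoxybenzoic acid), OOC(=O)c1cccc(Cl)c1
Why: Henbest hydroxyl-directed peracid epoxidation of the only electron-rich olefin, in which 1,3-allylic strain in the (Z)-allylic alcohol holds H9 in the olefin plane so that oxygen is delivered syn to the C9 hydroxyl and gives the threo epoxy alcohol with the C1/C10 geometry of the target (descriptors 1R,10S while C9 carries a free OH).

Step 9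
Reactants: 17 methyl (2E,5R)-5-hydroxy-5-[(2S,3R)-3-[(2S,3E)-2-hydroxy-3-methyl-5-oxopent-3-en-1-yl]-2-methyloxiran-2-yl]pent-2-enoate
Product: 19 (1R,3S,6S,7S,9R,10S)-1,10-epoxy-3,9-dihydroxy-13-norgermacr-4(E)-en-12,6-olide, via hydroxy ester 18 (not isolated)
Conditions: SmI2 (2.5 equiv, 0.1 M in THF, added over 8 h), t-BuOH (2.5 equiv), THF (0.002 M in 17), −20 °C to rt
Reagents that add atoms: none
Why: Proposed new method: SmI2 reduces only the conjugated aldehyde to a samarium-bound ketyl, whose C6 carbon now acts as a nucleophile and, held against the ester carbonyl by trivalent samarium, adds to the electrophilic β-carbon C7 of the (E)-enoate, after which a second electron and t-BuOH give the ester and the C6 samarium alkoxide lactonises (closest known chemistry: SmI2 ketyl–acrylate lactone synthesis and SmI2 ketyl–olefin closures of eight-membered rings); the trans C6/C7 relationship (6S,7S) is expected because the (E)-enoate and the (E)-C4=C5 olefin let the chain close only with H6 and H7 anti, the facial sense is expected to follow a folding that keeps the C3 and C9 hydroxyls on the outside of the forming ring, and the C3 hydroxyl is kept free because a γ-acyloxy group would be expelled from the ketyl.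

Step 10
Reactants: 19 (1R,3S,6S,7S,9R,10S)-1,10-epoxy-3,9-dihydroxy-13-norgermacr-4(E)-en-12,6-olide
Product: 21 (1R,3S,6S,7S,9R,10S,11R)-1,10-epoxy-3,9-dihydroxygermacr-4(E)-en-12,6-olide, via trilithium enolate 20 (not isolated)
Conditions: LiN(i-Pr)2 (3.3 equiv), THF, −78 °C; MeI (3 equiv), −78 to −40 °C; AcOH quench at −78 °C
Reagents that add atoms: iodomethane, CI
Why: Lactone enolate C-alkylation with the two hydroxyls carried as lithium alkoxides, in which the electrophile enters the trans-fused γ-lactone enolate anti to the pseudo-axial H7 and so places the new methyl cis to C8 (11R).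

Step 11
Reactants: 21 (1R,3S,6S,7S,9R,10S,11R)-1,10-epoxy-3,9-dihydroxygermacr-4(E)-en-12,6-olide
Product: 22 (1R,3S,6S,7S,9R,10R,11R)-3,9-diacetoxy-1,10-epoxygermacr-4(E)-en-12,6-olide (CNP0250285.3)
Conditions: Ac2O (6 equiv), pyridine, DMAP (10 mol %), CH2Cl2, rt
Reagents that add atoms: acetic anhydride, CC(=O)OC(C)=O
Why: DMAP-catalysed acetylation of both secondary alcohols, which touches no stereocentre (the C10 descriptor changes from S to R only because the C9 acetate changes the CIP priorities) and is tolerated by oxirane and lactone.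

## Compound list

1 | (E)-4,4-dimethoxy-2-methylbut-2-enal | COC(OC)/C=C(\C)C=O | starting material
2 | allylmagnesium bromide | C=CC[Mg]Br | starting material
3 | (−)-B-allyldiisopinocampheylborane (not isolated) | C=CCB([C@@H]1C[C@@H]2C[C@@H](C2(C)C)[C@H]1C)[C@@H]1C[C@@H]2C[C@@H](C2(C)C)[C@H]1C | intermediate
4 | (S,E)-7,7-dimethoxy-5-methylhepta-1,5-dien-4-yl diisopinocampheylborinate (not isolated) | C=CC[C@H](OB([C@@H]1C[C@@H]2C[C@@H](C2(C)C)[C@H]1C)[C@@H]1C[C@@H]2C[C@@H](C2(C)C)[C@H]1C)/C(C)=C/C(OC)OC | intermediate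
5 | (S,E)-7,7-dimethoxy-5-methylhepta-1,5-dien-4-ol | C=CC[C@H](O)/C(C)=C/C(OC)OC | intermediate
6 | methacryloyl chloride | CC(=C)C(Cl)=O | starting material
7 | (S,E)-7,7-dimethoxy-5-methylhepta-1,5-dien-4-yl 2-methylprop-2-enoate | C=CC[C@H](OC(=O)C(C)=C)/C(C)=C/C(OC)OC | intermediate
8 | (S)-6-[(E)-4,4-dimethoxybut-2-en-2-yl]-3-methyl-5,6-dihydro-2H-pyran-2-one | O=C1O[C@@H](CC=C1C)/C(C)=C/C(OC)OC | intermediate
9 | (2RS,6S)-6-[(E)-4,4-dimethoxybut-2-en-2-yl]-3-methyl-5,6-dihydro-2H-pyran-2-ol | OC1O[C@@H](CC=C1C)/C(C)=C/C(OC)OC | intermediate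
10 | (+)-B-allyldiisopinocampheylborane (not isolated) | C=CCB([C@H]1C[C@H]2C[C@H](C2(C)C)[C@@H]1C)[C@H]1C[C@H]2C[C@H](C2(C)C)[C@@H]1C | intermediate
11 | (2Z,5S,6E)-5-hydroxy-8,8-dimethoxy-2,6-dimethylocta-2,6-dienal (open form of 9, not isolated) | O=C/C(C)=C\C[C@H](O)/C(C)=C/C(OC)OC | intermediate
12 | (4R,5Z,8S,9E)-8-hydroxy-11,11-dimethoxy-5,9-dimethylundeca-1,5,9-trien-4-yl diisopinocampheylborinate (not isolated) | C=CC[C@@H](OB([C@H]1C[C@H]2C[C@H](C2(C)C)[C@@H]1C)[C@H]1C[C@H]2C[C@H](C2(C)C)[C@@H]1C)/C(C)=C\C[C@H](O)/C(C)=C/C(OC)OC | intermediate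
13 | (4R,5Z,8S,9E)-11,11-dimethoxy-5,9-dimethylundeca-1,5,9-triene-4,8-diol | C=CC[C@@H](O)/C(C)=C\C[C@H](O)/C(C)=C/C(OC)OC | intermediate
14 | methyl acrylate | COC(=O)C=C | starting material
15 | methyl (2E,5R,6Z,9S,10E)-5,9-dihydroxy-12,12-dimethoxy-6,10-dimethyldodeca-2,6,10-trienoate | COC(=O)/C=C/C[C@@H](O)/C(C)=C\C[C@H](O)/C(C)=C/C(OC)OC | intermediate
16 | methyl (2E,5R,6Z,9S,10E)-5,9-dihydroxy-6,10-dimethyl-12-oxododeca-2,6,10-trienoate | COC(=O)/C=C/C[C@@H](O)/C(C)=C\C[C@H](O)/C(C)=C/C=O | intermediate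
17 | methyl (2E,5R)-5-hydroxy-5-[(2S,3R)-3-[(2S,3E)-2-hydroxy-3-methyl-5-oxopent-3-en-1-yl]-2-methyloxiran-2-yl]pent-2-enoate | COC(=O)/C=C/C[C@@H](O)[C@]1(C)O[C@@H]1C[C@H](O)/C(C)=C/C=O | intermediate
18 | methyl (1R,3S,6S,7S,9R,10S)-1,10-epoxy-3,6,9-trihydroxy-13-norgermacr-4(E)-en-12-oate (not isolated) | O[C@H]1C[C@H]2O[C@@]2(C)[C@H](O)C[C@@H](CC(=O)OC)[C@H](O)/C=C/1C | intermediate
19 | (1R,3S,6S,7S,9R,10S)-1,10-epoxy-3,9-dihydroxy-13-norgermacr-4(E)-en-12,6-olide | O[C@H]1C[C@H]2O[C@@]2(C)[C@H](O)C[C@@H]2[C@@H](/C=C/1C)OC(=O)C2 | intermediate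
20 | trilithium 3,9-dialkoxide–lactone enolate of 19 (not isolated) | [Li+].[Li+].[Li+].[O-][C@H]1C[C@H]2O[C@@]2(C)[C@H]([O-])C[C@@H]2[C@@H](/C=C/1C)OC([O-])=C2 | intermediate
21 | (1R,3S,6S,7S,9R,10S,11R)-1,10-epoxy-3,9-dihydroxygermacr-4(E)-en-12,6-olide | O[C@H]1C[C@H]2O[C@@]2(C)[C@H](O)C[C@@H]2[C@@H](/C=C/1C)OC(=O)[C@@H]2C | intermediate
22 | (1R,3S,6S,7S,9R,10R,11R)-3,9-diacetoxy-1,10-epoxygermacr-4(E)-en-12,6-olide (CNP0250285.3) | CC(=O)O[C@H]1C[C@H]2O[C@@]2(C)[C@H](OC(C)=O)C[C@@H]2[C@@H](/C=C/1C)OC(=O)[C@@H]2C | target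

## Step count and risks

Total steps: 11. Longest linear sequence: 11.

The three steps most likely to fail:

**Step 9 (SmI2 ring closure).** This is the least certain step. The conjugated ketyl may be reduced further or dimerise before the slow ten-membered closure, and the facial sense of the closure relative to C3, C9 and the oxirane is not secured by a firm model. The fallback closes the same ring with a persistent allyl-chromium nucleophile. It sets out from 13: cross-metathesis with (E)-1,4-dibromobut-2-ene (second-generation Hoveyda–Grubbs catalyst, CH2Cl2, 40 °C) gives (2E,5R,6Z,9S,10E)-1-bromo-12,12-dimethoxy-6,10-dimethyldodeca-2,6,10-triene-5,9-diol F1. PPTS in wet acetone frees the enal (2E,4S,6Z,8R,10E)-12-bromo-4,8-dihydroxy-3,7-dimethyldodeca-2,6,10-trienal F2. Buffered mCPBA, directed as in step 8, gives (2E,4S)-5-[(2R,3S)-3-[(1R,3E)-5-bromo-1-hydroxypent-3-en-1-yl]-3-methyloxiran-2-yl]-4-hydroxy-3-methylpent-2-enal F3. CrCl2 (6 equiv) in THF at high dilution then closes C6–C7 by intramolecular Nozaki–Hiyama allylation through a chair transition state (anti, hence trans at C6/C7), giving (1R,3S,6S,7S,9R,10S)-1,10-epoxy-13-norgermacra-4(E),11-diene-3,6,9-triol F4. 9-BBN followed by NaOH/H2O2 hydroborates only the vinyl group to (1R,3S,6S,7R,9R,10S)-1,10-epoxy-13-norgermacr-4(E)-ene-3,6,9,12-tetraol F5. TEMPO (cat.) with PhI(OAc)2 oxidises the primary alcohol through the lactol to the lactone, which comes back to the route at 19.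

**Step 5 (allylboration of the lactol).** The lactol is mostly closed and its hydroxyl consumes reagent, so conversion and ee may be poor. The fallback builds C9 on a separate piece and locks the Z olefin with a silicon tether. It sets out from 5. Methacrolein is allylated with the (+)-Ipc2BOMe/allylmagnesium bromide reagent to give (R)-2-methylhexa-1,5-dien-3-ol F6. Cross-metathesis of its monosubstituted olefin with methyl acrylate gives methyl (R,E)-5-hydroxy-6-methylhepta-2,6-dienoate F7. Compound 5 is silylated with i-Pr2SiCl2/imidazole and the chlorosilane is then treated with F7 to give the mixed silaketal methyl (2E,5R)-5-[({[(4S,5E)-7,7-dimethoxy-5-methylhepta-1,5-dien-4-yl]oxy}di(propan-2-yl)silyl)oxy]-6-methylhepta-2,6-dienoate F8. Ring-closing metathesis (second-generation Grubbs catalyst, toluene, 80 °C) closes the eight-membered ring methyl (2E)-4-[(4R,5Z,8S)-8-[(E)-4,4-dimethoxybut-2-en-2-yl]-5-methyl-2,2-di(propan-2-yl)-1,3-dioxa-2-silacyclooct-5-en-4-yl]but-2-enoate F9, in which the new trisubstituted olefin can only be Z. HF·pyridine buffered with pyridine removes the silicon and comes back to the route at 15.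

**Step 10 (methylation of the epoxy diol lactone).** The trianion may react sluggishly, and the facial preference is argued by analogy with trans-fused lactones. The fallback sets the centre by protonation instead of alkylation, and sets out from 19. If the alkylation gives mainly the C11 epimer (1R,3S,6S,7S,9R,10S,11S)-1,10-epoxy-3,9-dihydroxygermacr-4(E)-en-12,6-olide F10, the electrophile prefers the other face. F10 is then deprotonated again with LiN(i-Pr)2 (3.3 equiv, THF, −78 °C) and the enolate is protonated kinetically with 2,6-di-tert-butylphenol. The proton enters from that same preferred face and turns the methyl to the 11R side, which comes back to the route at 21.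

## Further compounds

F1 | step 9 | (2E,5R,6Z,9S,10E)-1-bromo-12,12-dimethoxy-6,10-dimethyldodeca-2,6,10-triene-5,9-diol | BrC/C=C/C[C@@H](O)/C(C)=C\C[C@H](O)/C(C)=C/C(OC)OC
F2 | step 9 | (2E,4S,6Z,8R,10E)-12-bromo-4,8-dihydroxy-3,7-dimethyldodeca-2,6,10-trienal | BrC/C=C/C[C@@H](O)/C(C)=C\C[C@H](O)/C(C)=C/C=O
F3 | step 9 | (2E,4S)-5-[(2R,3S)-3-[(1R,3E)-5-bromo-1-hydroxypent-3-en-1-yl]-3-methyloxiran-2-yl]-4-hydroxy-3-methylpent-2-enal | BrC/C=C/C[C@@H](O)[C@]1(C)O[C@@H]1C[C@H](O)/C(C)=C/C=O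
F4 | step 9 | (1R,3S,6S,7S,9R,10S)-1,10-epoxy-13-norgermacra-4(E),11-diene-3,6,9-triol | O[C@H]1C[C@H]2O[C@@]2(C)[C@H](O)C[C@@H](C=C)[C@H](O)/C=C/1C
F5 | step 9 | (1R,3S,6S,7R,9R,10S)-1,10-epoxy-13-norgermacr-4(E)-ene-3,6,9,12-tetraol | O[C@H]1C[C@H]2O[C@@]2(C)[C@H](O)C[C@@H](CCO)[C@H](O)/C=C/1C
F6 | step 5 | (R)-2-methylhexa-1,5-dien-3-ol | C=CC[C@@H](O)C(C)=C
F7 | step 5 | methyl (R,E)-5-hydroxy-6-methylhepta-2,6-dienoate | COC(=O)/C=C/C[C@@H](O)C(C)=C
F8 | step 5 | methyl (2E,5R)-5-[({[(4S,5E)-7,7-dimethoxy-5-methylhepta-1,5-dien-4-yl]oxy}di(propan-2-yl)silyl)oxy]-6-methylhepta-2,6-dienoate | COC(=O)/C=C/C[C@@H](O[Si](C(C)C)(C(C)C)O[C@@H](CC=C)/C(C)=C/C(OC)OC)C(C)=C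
F9 | step 5 | methyl (2E)-4-[(4R,5Z,8S)-8-[(E)-4,4-dimethoxybut-2-en-2-yl]-5-methyl-2,2-di(propan-2-yl)-1,3-dioxa-2-silacyclooct-5-en-4-yl]but-2-enoate | COC(=O)/C=C/C[C@H]1O[Si](C(C)C)(C(C)C)O[C@@H](C/C=C1/C)/C(C)=C/C(OC)OC
F10 | step 10 | (1R,3S,6S,7S,9R,10S,11S)-1,10-epoxy-3,9-dihydroxygermacr-4(E)-en-12,6-olide | O[C@H]1C[C@H]2O[C@@]2(C)[C@H](O)C[C@@H]2[C@@H](/C=C/1C)OC(=O)[C@H]2C
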